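Assumptions: atom labels C1–C8a and O2 follow the target's isochromene (azaphilone) numbering. Compounds 2, 8 and 14 are taken as commercial. Compounds 18–21 are carried as mixtures at C4a, because that centre becomes sp2 in the last step.

## Retrosynthetic overview
1. The route uses no arene precursor, no oxidative dearomatization and no late esterification. The vinylogous pyranone chromophore stays masked as a 4-alkynyl-4-hydroxycyclohexanone until the last step.
2. Ring B forms last. One acid step dehydrates the carbinol, removes all four acid-labile groups and closes C1–OH onto C3 (6-endo).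
3. The C7 ketol comes from osmylation of a C6=C7 cyclohexene anti to the C8 orsellinate, followed by oxidation of C6–OH.
4. Ring A forms first, by RCM of an allyl group (C5–C6) with an isopropenyl group (C7). Both the allyl group and the enynoate are added to the C4a carbonyl.
5. C8 and C8a come from an Evans syn aldol of a β-tert-butoxypropionyl imide with methacrolein. The orsellinate is attached to this acyclic aldol.

## Route

**Step 1**
Reactants: 1 (S)-4-benzyl-1,3-oxazolidin-2-one; 2 3-(tert-butoxy)propanoic acid
Product: 3 (S)-4-benzyl-3-[3-(tert-butoxy)propanoyl]-1,3-oxazolidin-2-one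
Conditions: PivCl, Et3N, THF, −20 °C; then LiCl, 1, → rt
Reagents that add atoms: none (both partners are numbered reactants)
Why: Mixed-anhydride N-acylation (standard Evans imide formation) creates no stereocentre and leaves the tert-butyl ether untouched.

**Step 2**
Reactants: 3; 4 methacrolein
Product: 5 (S)-4-benzyl-3-[(2S,3S)-2-(tert-butoxymethyl)-3-hydroxy-4-methylpent-4-enoyl]-1,3-oxazolidin-2-one
Conditions: Bu2BOTf, Et3N, CH2Cl2, −78 → 0 °C; 4, −78 → 0 °C; H2O2, MeOH, pH 7 buffer
Reagents that add atoms: none
Why: In this Evans syn aldol the Z-boron enolate reacts through a Zimmerman–Traxler chair on the face opposite the benzyl group, setting C8a (S) and C8 (S) in the syn relationship that becomes O8/C1 trans in ring A.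

**Step 3**
Reactants: 5; 6 N,O-dimethylhydroxylamine hydrochloride
Product: 7 (2S,3S)-2-(tert-butoxymethyl)-3-hydroxy-N-methoxy-N,4-dimethylpent-4-enamide
Conditions: AlMe3, 6, CH2Cl2, −10 °C → rt
Reagents that add atoms: 6, MeNH(OMe)·HCl, CNOC.Cl
Why: Aluminium-amide transamidation (Weinreb amide formation) is assisted by the free β-hydroxyl, releases the auxiliary and does not enolise C8a.

**Step 4**
Reactants: 8 methyl orsellinate (methyl 2,4-dihydroxy-6-methylbenzoate); 9 chloromethyl methyl ether
Product: 10 methyl 2,4-bis(methoxymethoxy)-6-methylbenzoate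
Conditions: NaH, 9, DMF, 0 °C → rt
Reagents that add atoms: 9, MOMCl, COCCl
Why: Williamson-type O-alkylation of both phenoxides gives acetals that survive base, Ru, Os and DMP and fall off in the final acid step.

**Step 5**
Reactants: 10
Product: 11 2,4-bis(methoxymethoxy)-6-methylbenzoic acid
Conditions: KOH, MeOH–H2O, reflux; careful acidification to pH 4
Reagents that add atoms: KOH/water, [K+].[OH-] and O
Why: Forcing saponification is needed for the 2,6-disubstituted benzoate, and MOM ethers are stable to base.

**Step 6**
Reactants: 7; 11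
Product: 12 (3S,4S)-4-(tert-butoxymethyl)-5-[methoxy(methyl)amino]-2-methyl-5-oxopent-1-en-3-yl 2,4-bis(methoxymethoxy)-6-methylbenzoate
Conditions: 11, 1-chloro-N,N,2-trimethylpropenylamine, CH2Cl2, 0 °C; then 7, DMAP, Et3N, 0 °C → rt
Reagents that add atoms: none
Why: DMAP-catalysed acylation with the neutral-generated acid chloride puts the hindered ester on the least crowded intermediate of the route with retention at C8, and the amide α-H is too weakly acidic for E1cB loss of the new ester.

**Step 7**
Reactants: 13 propargyl alcohol; 14 tert-butyl (triphenylphosphoranylidene)acetate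
Product: 15 tert-butyl (E)-pent-2-en-4-ynoate
Conditions: MnO2, 14, CH2Cl2, rt
Reagents that add atoms: 14, CC(C)(C)OC(=O)C=P(c1ccccc1)(c1ccccc1)c1ccccc1
Why: In this tandem oxidation–Wittig reaction propynal is trapped as it forms, and the stabilised ylide gives the E-enoate.

**Step 8**
Reactants: 12; 15
Product: 16 tert-butyl (2E,7S,8S)-8-{[2,4-bis(methoxymethoxy)-6-methylbenzoyl]oxy}-7-(tert-butoxymethyl)-9-methyl-6-oxodeca-2,9-dien-4-ynoate
Conditions: 15, LiHMDS, THF, −78 °C; 12, −78 → −20 °C; AcOH quench at −78 °C; used crude
Reagents that add atoms: none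
Why: In this Weinreb ketone synthesis the weakly basic acetylide adds once, the chelated tetrahedral intermediate hides the ketone until the acidic quench, and so C8a is not epimerised, the β-aroyloxy group is not eliminated and the 2,6-disubstituted benzoate is not attacked.

**Step 9**
Reactants: 16; 17 allyl bromide
Product: 18 tert-butyl (2E,7S,8S)-8-{[2,4-bis(methoxymethoxy)-6-methylbenzoyl]oxy}-7-(tert-butoxymethyl)-6-hydroxy-9-methyl-6-(prop-2-enyl)deca-2,9-dien-4-ynoate (C6 = C4a epimers)
Conditions: In, 17, THF–sat. aq NH4Cl, rt
Reagents that add atoms: 17, C=CCBr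
Why: Indium Barbier allylation adds 1,2 to the ynone under non-basic conditions, removes the acidic α-carbonyl position at C8a and brings in C5–C6, while the new carbinol centre is irrelevant because it is destroyed in Step 13.

**Step 10**
Reactants: 18
Product: 19 (1S,6S)-5-[(3E)-5-tert-butoxy-5-oxopent-3-en-1-ynyl]-6-(tert-butoxymethyl)-5-hydroxy-2-methylcyclohex-2-en-1-yl 2,4-bis(methoxymethoxy)-6-methylbenzoate
Conditions: Hoveyda–Grubbs II (5 mol %), toluene, 60 °C (–C2H4)
Reagents that add atoms: none
Why: Ring-closing metathesis starts at the allyl group and closes on the isopropenyl group to give the C6=C7 cyclohexene (ring A), while the internal electron-poor alkyne could only give a four-membered ring from that carbene and the enoate is metathesis-inert.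

**Step 11**
Reactants: 19
Product: 20 (1S,2S,3S,6S)-5-[(3E)-5-tert-butoxy-5-oxopent-3-en-1-ynyl]-6-(tert-butoxymethyl)-2,3,5-trihydroxy-2-methylcyclohexyl 2,4-bis(methoxymethoxy)-6-methylbenzoate (6-OH and 7-OH both on the face opposite O8)
Conditions: OsO4 (10 mol %), NMO, MeSO2NH2, acetone–H2O, rt
Reagents that add atoms: OsO4, O=[Os](=O)(=O)=O; NMO, C[N+]1([O-])CCOCC1; water, O
Why: Upjohn syn-dihydroxylation takes the only electron-rich alkene from the face anti to the bulky allylic benzoate (Kishi-type anti selectivity, with A1,2 strain against the C7 methyl pushing the ester pseudoaxial), so 7-OH ends up trans to O8 and cis to C1, which is the target's C7 arrangement.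

**Step 12**
Reactants: 20
Product: 21 (1S,2R,6S)-5-[(3E)-5-tert-butoxy-5-oxopent-3-en-1-ynyl]-6-(tert-butoxymethyl)-2,5-dihydroxy-2-methyl-3-oxocyclohexyl 2,4-bis(methoxymethoxy)-6-methylbenzoate
Conditions: Dess–Martin periodinane, NaHCO3, CH2Cl2, 0 °C → rt
Reagents that add atoms: none
Why: Dess–Martin oxidation touches only the single secondary alcohol (C6), and C7 is quaternary so the new α-ketol can neither epimerise nor eliminate the C8 ester.

**Step 13**
Reactants: 21
Product: 22 target, (7R,8S,8aS)
Conditions: TFA–CH2Cl2 (1:1), anisole, 0 °C → rt; evaporate; THF–pH 7 buffer, rt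
Reagents that add atoms: none (net loss of H2O, 2 isobutene and 2 MOM)
Why: Proposed new method: the tertiary propargylic alcohol β to the C6 ketone either dehydrates via the C5 enol to the enynone or undergoes a Meyer–Schuster 1,3-shift to the C3 ketone, TFA meanwhile frees C1–OH, CO2H and both phenols, and C1–OH then adds 1,6 to C3 (6-endo-dig) or ketalises and dehydrates at C3, so both paths reach the same fully conjugated vinylogous ester as the thermodynamic sink without touching C7, C8 or C8a; the closest known reactions are acid-catalysed aldol dehydration, Meyer–Schuster rearrangement and the acid cyclisation of hydroxy-ynones to dihydropyranones.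

## Compound list
1 | (S)-4-benzyl-1,3-oxazolidin-2-one | O=C1N[C@@H](Cc2ccccc2)CO1 | starting material
2 | 3-(tert-butoxy)propanoic acid | CC(C)(C)OCCC(=O)O | starting material
3 | (S)-4-benzyl-3-[3-(tert-butoxy)propanoyl]oxazolidin-2-one | CC(C)(C)OCCC(=O)N1[C@@H](Cc2ccccc2)COC1=O | intermediate
4 | methacrolein | C=C(C)C=O | starting material
5 | Evans syn-aldol imide (2S,3S) | C=C(C)[C@@H](O)[C@H](COC(C)(C)C)C(=O)N1[C@@H](Cc2ccccc2)COC1=O | intermediate
6 | N,O-dimethylhydroxylamine hydrochloride | CNOC.Cl | starting material
7 | (2S,3S) Weinreb amide | C=C(C)[C@@H](O)[C@H](COC(C)(C)C)C(=O)N(C)OC | intermediate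
8 | methyl orsellinate | COC(=O)c1c(C)cc(O)cc1O | starting material
9 | chloromethyl methyl ether | COCCl | starting material
10 | methyl 2,4-bis(methoxymethoxy)-6-methylbenzoate | COCOc1cc(C)c(C(=O)OC)c(OCOC)c1 | intermediate
11 | 2,4-bis(methoxymethoxy)-6-methylbenzoic acid | COCOc1cc(C)c(C(=O)O)c(OCOC)c1 | intermediate
12 | O8-aroylated Weinreb amide (3S,4S) | C=C(C)[C@@H](OC(=O)c1c(C)cc(OCOC)cc1OCOC)[C@H](COC(C)(C)C)C(=O)N(C)OC | intermediate
13 | propargyl alcohol | C#CCO | starting material
14 | tert-butyl (triphenylphosphoranylidene)acetate | CC(C)(C)OC(=O)C=P(c1ccccc1)(c1ccccc1)c1ccccc1 | starting material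
15 | tert-butyl (E)-pent-2-en-4-ynoate | C#C/C=C/C(=O)OC(C)(C)C | intermediate
16 | β-aroyloxy ynone (7S,8S) | C=C(C)[C@@H](OC(=O)c1c(C)cc(OCOC)cc1OCOC)[C@H](COC(C)(C)C)C(=O)C#C/C=C/C(=O)OC(C)(C)C | intermediate
17 | allyl bromide | C=CCBr | starting material
18 | allyl/alkynyl tertiary carbinol diene (7S,8S; C4a epimers) | C=C(C)[C@@H](OC(=O)c1c(C)cc(OCOC)cc1OCOC)[C@H](COC(C)(C)C)C(O)(CC=C)C#C/C=C/C(=O)OC(C)(C)C | intermediate
19 | RCM cyclohexene (1S,6S) | Cc1cc(OCOC)cc(OCOC)c1C(=O)O[C@H]1[C@H](COC(C)(C)C)C(O)(C#C/C=C/C(=O)OC(C)(C)C)CC=C1C | intermediate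
20 | triol (1S,2S,3S,6S) | Cc1cc(OCOC)cc(OCOC)c1C(=O)O[C@H]1[C@H](COC(C)(C)C)C(O)(C#C/C=C/C(=O)OC(C)(C)C)C[C@H](O)[C@]1(C)O | intermediate
21 | α-ketol / β-hydroxy ketone (1S,2R,6S) | Cc1cc(OCOC)cc(OCOC)c1C(=O)O[C@H]1[C@H](COC(C)(C)C)C(O)(C#C/C=C/C(=O)OC(C)(C)C)CC(=O)[C@]1(C)O | intermediate
22 | target (7R,8S,8aS) | Cc1cc(O)cc(O)c1C(=O)O[C@H]1[C@@H]2COC(/C=C/C(=O)O)=CC2=CC(=O)[C@]1(C)O | target

## Summary
Total steps: 13.
Longest linear sequence: 10 (Steps 1, 2, 3, 6, 8, 9, 10, 11, 12, 13).

Steps most likely to fail, each with a fallback: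
1. **Step 13 (acid cascade).**
   - Risk: 5-exo closure, O8→O1 acyl shift or alkylation of the free resorcinol may compete with the desired closure.
   - Fallback: drop the latent-alkynol idea.
     - Use an O1 silyl ether instead of the tert-butyl ether.
     - Add allylMgBr to 12 in place of the acetylide, then run RCM, OsO4 and oxidation to reach the cyclohexane-1,3-dione.
     - Triflate the less hindered C4a enol oxygen and couple with 15 (Sonogashira).
     - Desilylate, close ring B as a separate step, and deprotect last.
2. **Step 11 (osmylation).**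
   - Risk: facial selectivity may be eroded by the homoallylic CH2OtBu group and the C4a substituents.
   - Fallback: ozonolyse both terminal alkenes of 18 to the C7 methyl ketone / C6 aldehyde. Then close ring A by a triazolium-NHC intramolecular crossed benzoin. This forms the C6–C7 bond and gives 21 directly, with 7-OH equatorial and trans to O8.
3. **Step 8 (enynoate acetylide on a β-aroyloxy Weinreb amide; sensitive ynone 16).**
   - Risk: the acetylide may be too unreactive or unstable, and 16 may eliminate or epimerise.
   - Fallback: add lithium (trimethylsilyl)acetylide instead and carry the silyl alkyne through ring A construction. After desilylation, attach the side chain by Sonogashira coupling with tert-butyl (E)-3-iodoacrylate just before the final acid step.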